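**Numbering used throughout:** 1 2-methoxyresorcinol; 2 iminium chloride; 3 dihydroxy aldehyde; 4 bis(benzyl) aldehyde; 5 aryl formate; 6 phenol; 7 aryl triflate; 8 1,2,3,4-tetramethoxybenzene; 9 vinylboronic acid pinacol ester; 10 aryllithium; 11 vinylboron ate complex; 12 benzylic boronic ester; 13 homologated boronic ester; 14 primary alcohol; 15 diphenol alcohol; 16 target.

## Analysis of the target

The target 16 is an isoflavan, a chroman with ring A (benzene), ring C (O1, C2H2, C3H, C4H2) and ring B (a 2,3,4,5-tetramethoxyphenyl group on C3). Ring A carries a free hydroxyl at C7 and a methoxy group at C8. C3 is the only stereocentre and must be S. It is a tertiary C–H flanked by two methylene groups, so only absolute control is needed, but no neighbouring polar group can relay it. In 16 the centre is configurationally safe, because neither C2 nor C4 is a carbonyl carbon; many classical isoflavonoid routes pass through C4 ketones or C2 lactones in which this C–H is acidic. The sensitive functions are the C7 phenol, which must be masked through the organometallic steps, and two very electron-rich arenes. The difficulty is to join ring B and C4 to C3 with absolute control, although the two alkyl arms of C3 differ only at their far ends and ortho-oxygen substituents crowd both aryl–carbon bonds (C3–C1' and C4–C4a). The strategy rests on reading C3–C4 as a vinylboron unit: C3 carries boron in place of C2 and receives ring B, and C4 is the terminal alkene carbon that bonds to C4a of ring A. The boron at C3 is later exchanged for the C2 methylene with retention, so the stereocentre is born as a non-enolisable benzylic boronic ester.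

## Retrosynthetic reasoning

16 to 15: The O1–C2 bond is cut first. It is the only heteroatom bond of ring C, and closing it by substitution at the primary C2 (Mitsunobu etherification) does not touch C3. Only the phenol ortho to the side chain can reach C2 through a six-membered transition state, so regiochemistry is decided by ring size and the C7 phenol need not be distinguished by a protecting group.

15 to 14: Both phenols are therefore carried as benzyl ethers. One alkylation installs them, they survive organolithium, palladium and peroxide chemistry, and one hydrogenolysis removes them.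

14 to 12 (through 13): C2 is removed as a one-carbon unit. The C3–C2 bond is formed by a Matteson-type insertion into the C3–B bond of 12, which migrates the secondary benzylic carbon with retention, and the new C–B bond of 13 is oxidised to the alcohol. This is what lets boron stand in for C2 in the key step.

12 to 7, 9 and 10 (through 11): The two skeletal bonds at the vinyl unit are cut together, C3–C1' to ring B and C4–C4a to ring A. In the forward direction 10 and 9 give the ate complex 11, and a chiral palladium catalyst couples it with 7. Cutting here places the creation of C3 in the same step as both C–C bonds and needs no carbonyl group next to C3 at any stage. A triflate is chosen as electrophile because its non-coordinating counter-ion keeps the arylpalladium cationic.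

10 to 8: The aryllithium is taken from 8 by directed ortho-lithiation rather than from a bromide. The two ring hydrogens of 8 are equivalent and each is ortho to a methoxy group, so no regiochemical question arises, and no lithium halide is formed that could block the cationic palladium pathway.

7 to 1 (through 6, 5, 4, 3 and 2): The triflate comes from phenol 6, and the phenol oxygen is introduced as a formyl group that is later exchanged for oxygen. Formylation of 1 can only occur at the position ortho to one hydroxyl and para to the other, which fixes the 1,2,3,4-tetraoxygenated pattern. Double benzylation, peracid oxidation of the aldehyde to the formate 5, its cleavage to 6 and O-triflation complete the sequence.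

## Alternatives that were turned down

Alternative 1: Ring B itself is disconnected and traced back to a four-membered ring. The acetylide of (3S)-7-benzyloxy-3-ethynyl-8-methoxychroman A3 would add to dimethyl squarate A4 to give the alkynyl hydroxycyclobutenone A2. Heating A2 opens the cyclobutenone to an alkynyl ketene that closes C1'–C2' and delivers the dimethoxybenzoquinone A1 on an intact chroman. In its favour, the oxygenation pattern of ring B is fixed by construction, the key step needs no reagent, and C3 is not touched. Against it, the step builds a ring whose substitution pattern is available in 8, and it leaves the real problem unsolved: C3 must already be present in A3, which needs its own asymmetric synthesis and its own chroman closure. After A1, a quinone reduction, a double O-methylation and a debenzylation are still required. On regiocontrol and mildness this route is at least equal to the chosen one. The chosen route obtains ring B by one lithiation of 8, spends its key step on C3 and is shorter by several steps.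

Alternative 2: C3 is excised as a single carbon carrying ring B, and ring C is contracted to the furan of 6-benzyloxy-7-methoxybenzofuran A6. The arylchlorocarbene released from 3-chloro-3-(2,3,4,5-tetramethoxyphenyl)-3H-diazirine A7 would cyclopropanate the furan double bond, and ring opening with loss of chloride would give the chromenylium salt A5, forming C2–C3 and C3–C4 at once. This is the most convergent option and is stronger than the chosen route in bonds per step and in having ring C closed by the key step itself. Against it, A5 is flat: C3 is sp2, so the stereocentre must come from a later enantioselective reduction of a cationic, nucleophile-sensitive heterocycle through an isoflavene stage. A7 carries four donor groups, which favour ionisation of the C–Cl bond and make the carbene less electrophilic. The furan double bond of A6 is also a weaker nucleophile than the pyrrole-type substrates for which such carbon insertions are best established. In place of this convergence, the chosen route creates C3 in the same event as the two C–C bonds and as a centre that cannot epimerise.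

Alternative 3: Ring C is cut at C3–C4 and O1–C2 with C2 at the carboxyl level. Fluoride would unmask the ortho-quinone methide A9, a chiral N-heterocyclic carbene would convert the acyl imidazole A10 into an azolium enolate, and conjugate addition followed by O-acylation would close the lactone A8. This forms ring C and C3 together without a metal, so it equals the chosen route in bonds per step and is stronger in closing the ring directly. Against it, C3 in A8 is alpha to an aryl ester carbonyl and also benzylic, and it is formed in a basic medium, so its configuration is exposed to enolisation from the moment it exists. The methide carbon (C4) is unsubstituted, so facial control rests entirely on the planar enolate. Removal of the C2 carbonyl needs reduction through an α-aryl aldehyde oxidation level and a second ring closure, which adds steps and a second chance of racemisation. A9 and A10 each also require several steps. In the chosen route C3 is never next to a carbonyl group.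

Key step: step 5

Assumption: the (αS,αS,Rp,Rp) antipode of the ferrocenyl bisphosphine is taken to give the (S)-boronic ester 12, by analogy with aryl migrations onto simple vinylboron ate complexes; the sense is to be checked on 12 by oxidising a sample to the secondary alcohol, and the mirror-image ligand is used if it proves reversed.

## Route

Step 1
Reactants: 1 2-methoxyresorcinol
Product: 3 2,4-dihydroxy-3-methoxybenzaldehyde, via iminium chloride 2 (not isolated)
Conditions: POCl3, DMF, MeCN, −15 °C → rt; then H2O, 50 °C
Reagents that add atoms: N,N-dimethylformamide CN(C)C=O; water O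
Why: Vilsmeier–Haack formylation; the chloroiminium ion attacks the position ortho to one hydroxyl and para to the other (C4 and C6 of 1 are equivalent, C5 is meta to both), and the iminium salt 2 is deactivated toward a second attack before water hydrolyses it to the aldehyde.

Step 2
Reactants: 3 2,4-dihydroxy-3-methoxybenzaldehyde
Product: 4 2,4-bis(benzyloxy)-3-methoxybenzaldehyde
Conditions: BnBr (2.4 equiv), K2CO3, DMF, 60 °C
Reagents that add atoms: benzyl bromide BrCc1ccccc1
Why: Williamson ether synthesis on both phenoxides; the hydrogen-bonded 2-hydroxyl reacts more slowly than the 4-hydroxyl, which is why excess halide and warming are used.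

Step 3
Reactants: 4 2,4-bis(benzyloxy)-3-methoxybenzaldehyde
Product: 6 2,4-bis(benzyloxy)-3-methoxyphenol, via aryl formate 5 (not isolated)
Conditions: mCPBA, CH2Cl2, 0 °C → rt; then KOH, MeOH/H2O, rt, N2; acidify
Reagents that add atoms: meta-chloroperoxybenzoic acid OOC(=O)c1cccc(Cl)c1
Why: Baeyer–Villiger oxidation (Dakin-type); the aryl group, activated by ortho- and para-alkoxy donors, migrates in preference to hydrogen to give the formate 5, which is saponified to the phenol under exclusion of air.

Step 4
Reactants: 6 2,4-bis(benzyloxy)-3-methoxyphenol
Product: 7 2,4-bis(benzyloxy)-3-methoxyphenyl trifluoromethanesulfonate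
Conditions: Tf2O, pyridine, CH2Cl2, 0 °C
Reagents that add atoms: trifluoromethanesulfonic anhydride O=S(=O)(OS(=O)(=O)C(F)(F)F)C(F)(F)F
Why: O-sulfonylation of a phenol; benzyl and methyl ethers are inert to the anhydride at 0 °C.

Step 5
Reactants: 7 2,4-bis(benzyloxy)-3-methoxyphenyl trifluoromethanesulfonate; 8 1,2,3,4-tetramethoxybenzene; 9 vinylboronic acid pinacol ester
Product: 12 2-[(1S)-2-[2,4-bis(benzyloxy)-3-methoxyphenyl]-1-(2,3,4,5-tetramethoxyphenyl)ethyl]-4,4,5,5-tetramethyl-1,3,2-dioxaborolane, via aryllithium 10 (not isolated), via vinylboron ate complex 11 (not isolated)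
Conditions: 8 (1.35 equiv), n-BuLi (1.3 equiv), THF, 0 °C → rt; 9 (1.3 equiv), 0 °C → rt; then 7 (1.0 equiv), Pd(OAc)2 (2 mol%), (αS,αS,Rp,Rp)-1,1'-bis[bis(4-methoxy-3,5-dimethylphenyl)phosphino]-2,2'-bis[α-(dimethylamino)benzyl]ferrocene (2.4 mol%), THF, 60 °C
Reagents that add atoms: none
Why: This is a palladium-catalysed enantioselective conjunctive cross-coupling of a vinylboron ate complex with an aryl triflate, a known reaction type for which aryl migrating groups and aryl triflates are the established partners. Directed ortho-lithiation of 8 gives 10 free of lithium halide, and 10 adds to the boron of 9 to give the ate complex 11. Zerovalent palladium, formed in the flask from Pd(OAc)2 and the bisphosphine, inserts into the C–O bond of 7 to give a cationic arylpalladium triflate of divalent palladium, which binds the vinyl group of 11. This π-activation triggers a 1,2-metallate shift in which the tetramethoxyphenyl group moves from boron to the boron-bearing carbon (C3–C1') anti to the metal while palladium bonds to the terminal carbon; reductive elimination then forms C4–C4a and returns zerovalent palladium. No ring is closed in this step. C3 is the only new stereocentre and is set in the metallate shift by the alkene face that the chiral ferrocenyl bisphosphine lets palladium occupy; the resulting benzylic C–B centre has no pathway for epimerisation under the conditions. The step needs the metallate shift to outrun direct boron-to-palladium transfer of the aryl group and reductive elimination to outrun β-hydride elimination; the triflate counter-ion and the absence of halide keep palladium cationic and alkene-seeking, the wide bite angle of the ligand favours reductive elimination, and the electron-rich aryl group migrates readily. The slight deficit of n-BuLi relative to 8 ensures that no butyl ate complex competes.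

Step 6
Reactants: 12 2-[(1S)-2-[2,4-bis(benzyloxy)-3-methoxyphenyl]-1-(2,3,4,5-tetramethoxyphenyl)ethyl]-4,4,5,5-tetramethyl-1,3,2-dioxaborolane
Product: 14 (2S)-3-[2,4-bis(benzyloxy)-3-methoxyphenyl]-2-(2,3,4,5-tetramethoxyphenyl)propan-1-ol, via homologated boronic ester 13 (not isolated)
Conditions: BrCH2Cl, n-BuLi, THF, −78 °C → rt; then NaOH, H2O2, THF/H2O, 0 °C → rt
Reagents that add atoms: bromochloromethane ClCBr; hydrogen peroxide OO
Why: Matteson homologation followed by boronate oxidation; LiCH2Cl generated in the presence of 12 adds to boron, and on warming the secondary benzylic carbon migrates with loss of chloride and with retention at C3 to give 13. Alkaline peroxide then converts the primary C–B bond into the C2 hydroxyl; the carbenoid has decomposed before the migration occurs, which limits a second insertion.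

Step 7
Reactants: 14 (2S)-3-[2,4-bis(benzyloxy)-3-methoxyphenyl]-2-(2,3,4,5-tetramethoxyphenyl)propan-1-ol
Product: 15 4-[(2S)-3-hydroxy-2-(2,3,4,5-tetramethoxyphenyl)propyl]-2-methoxybenzene-1,3-diol
Conditions: H2 (1 atm), 10% Pd/C, EtOAc/MeOH, rt
Reagents that add atoms: none
Why: Hydrogenolysis of both benzyl aryl ethers; C3 carries no benzylic heteroatom, so its bonds and configuration are not affected.

Step 8
Reactants: 15 4-[(2S)-3-hydroxy-2-(2,3,4,5-tetramethoxyphenyl)propyl]-2-methoxybenzene-1,3-diol
Product: 16 (3S)-8-methoxy-3-(2,3,4,5-tetramethoxyphenyl)-3,4-dihydro-2H-chromen-7-ol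
Conditions: PPh3, DIAD, THF (0.01 M), 0 °C → rt
Reagents that add atoms: none
Why: Intramolecular Mitsunobu etherification; the primary alcohol is activated as an alkoxyphosphonium ion and the phenoxide ortho to the side chain displaces it at C2 in a 6-exo-tet closure of O1–C2. The C7 phenol cannot reach C2 within the molecule and high dilution suppresses its intermolecular reaction; C3 is not involved, so the S configuration is carried into 16.

## Compound list

1 | 2-methoxyresorcinol (2-methoxybenzene-1,3-diol) | COc1c(O)cccc1O | starting material
2 | [(2,4-dihydroxy-3-methoxyphenyl)methylidene]dimethylammonium chloride | C[N+](C)=Cc1ccc(O)c(OC)c1O.[Cl-] | intermediate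
3 | 2,4-dihydroxy-3-methoxybenzaldehyde | O=Cc1ccc(O)c(OC)c1O | intermediate
4 | 2,4-bis(benzyloxy)-3-methoxybenzaldehyde | O=Cc1ccc(OCc2ccccc2)c(OC)c1OCc1ccccc1 | intermediate
5 | 2,4-bis(benzyloxy)-3-methoxyphenyl formate | O=COc1ccc(OCc2ccccc2)c(OC)c1OCc1ccccc1 | intermediate
6 | 2,4-bis(benzyloxy)-3-methoxyphenol | Oc1ccc(OCc2ccccc2)c(OC)c1OCc1ccccc1 | intermediate
7 | 2,4-bis(benzyloxy)-3-methoxyphenyl trifluoromethanesulfonate | O=S(=O)(Oc1ccc(OCc2ccccc2)c(OC)c1OCc1ccccc1)C(F)(F)F | intermediate
8 | 1,2,3,4-tetramethoxybenzene | COc1ccc(OC)c(OC)c1OC | starting material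
9 | vinylboronic acid pinacol ester (2-ethenyl-4,4,5,5-tetramethyl-1,3,2-dioxaborolane) | C=CB1OC(C)(C)C(C)(C)O1 | starting material
10 | 2,3,4,5-tetramethoxyphenyllithium | [Li]c1cc(OC)c(OC)c(OC)c1OC | intermediate
11 | lithium ethenyl(pinacolato)(2,3,4,5-tetramethoxyphenyl)borate | [Li+].C=C[B-]1(OC(C)(C)C(C)(C)O1)c1cc(OC)c(OC)c(OC)c1OC | intermediate
12 | 2-[(1S)-2-[2,4-bis(benzyloxy)-3-methoxyphenyl]-1-(2,3,4,5-tetramethoxyphenyl)ethyl]-4,4,5,5-tetramethyl-1,3,2-dioxaborolane | COc1cc([C@H](Cc2ccc(OCc3ccccc3)c(OC)c2OCc2ccccc2)B2OC(C)(C)C(C)(C)O2)c(OC)c(OC)c1OC | intermediate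
13 | 2-[(2S)-3-[2,4-bis(benzyloxy)-3-methoxyphenyl]-2-(2,3,4,5-tetramethoxyphenyl)propyl]-4,4,5,5-tetramethyl-1,3,2-dioxaborolane | COc1cc([C@H](Cc2ccc(OCc3ccccc3)c(OC)c2OCc2ccccc2)CB2OC(C)(C)C(C)(C)O2)c(OC)c(OC)c1OC | intermediate
14 | (2S)-3-[2,4-bis(benzyloxy)-3-methoxyphenyl]-2-(2,3,4,5-tetramethoxyphenyl)propan-1-ol | COc1cc([C@H](Cc2ccc(OCc3ccccc3)c(OC)c2OCc2ccccc2)CO)c(OC)c(OC)c1OC | intermediate
15 | 4-[(2S)-3-hydroxy-2-(2,3,4,5-tetramethoxyphenyl)propyl]-2-methoxybenzene-1,3-diol | COc1cc([C@H](Cc2ccc(O)c(OC)c2O)CO)c(OC)c(OC)c1OC | intermediate
16 | (3S)-8-methoxy-3-(2,3,4,5-tetramethoxyphenyl)-3,4-dihydro-2H-chromen-7-ol | COc1cc([C@H]2COc3c(ccc(O)c3OC)C2)c(OC)c(OC)c1OC | target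

## Step count and least certain steps

Total: 8 steps. Longest linear sequence: 8 steps (1 to 16, steps 1 to 8); 8 and 9 enter in step 5 without steps of their own.

**Step 5 (key step).** The most likely failure is direct transfer of the tetramethoxyphenyl group from boron to palladium, giving a biaryl. Both partners carry ortho-oxygen substituents, which hinder binding of the cationic arylpalladium to the vinyl group and so slow the metallate shift relative to transmetallation. The same crowding may lower face selectivity, and oxidative addition into the electron-rich triflate may be slow. The fallback sets out from 4 and 8 and returns at 12. It is a stoichiometric lithiation–borylation in which C4–C4a already exists and only C3–C1' is formed in the stereodefining step.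
- Wittig methylenation of 4 (Ph3PCH3Br, KOt-Bu, THF) gives 1,3-bis(benzyloxy)-4-ethenyl-2-methoxybenzene F1.
- Hydroboration–oxidation (9-BBN, THF; NaOH, H2O2) gives 2-[2,4-bis(benzyloxy)-3-methoxyphenyl]ethanol F2.
- N,N-Diisopropylcarbamoyl chloride and Et3N give 2-[2,4-bis(benzyloxy)-3-methoxyphenyl]ethyl N,N-diisopropylcarbamate F3.
- Aryllithium 10, made from 8 as in step 5, is quenched with 2-isopropoxy-4,4,5,5-tetramethyl-1,3,2-dioxaborolane to give 4,4,5,5-tetramethyl-2-(2,3,4,5-tetramethoxyphenyl)-1,3,2-dioxaborolane F4.
- Enantioselective deprotonation of F3 with s-BuLi and (+)-sparteine (Et2O, −78 °C), addition of F4, and 1,2-migration of the aryl group with loss of the carbamate (MgBr2·OEt2, warming) should give 12. (+)-Sparteine is chosen because borylation proceeds with retention and the migration with inversion.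

**Step 6.** Capture of the hindered secondary benzylic boronic ester by the short-lived carbenoid may be incomplete, which after oxidation would show up as C–B oxidation without homologation. A second insertion into the less hindered primary boronic ester is the other risk. The fallback sets out from 12 and returns at 14.
- Zweifel olefination of 12 (CH2=CHMgBr, THF; I2, MeOH, −78 °C; NaOMe) gives, with retention at C3, 1-[(2R)-1-[2,4-bis(benzyloxy)-3-methoxyphenyl]but-3-en-2-yl]-2,3,4,5-tetramethoxybenzene F5. The descriptor changes only through the priority rules.
- Lemieux–Johnson cleavage (OsO4 cat., NaIO4, 2,6-lutidine, dioxane/H2O) gives (2S)-3-[2,4-bis(benzyloxy)-3-methoxyphenyl]-2-(2,3,4,5-tetramethoxyphenyl)propanal F6.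
- F6 is reduced at once (NaBH4, MeOH, 0 °C) to 14, so that the α-aryl aldehyde has little time to enolise.

**Step 8.** Ring closure competes with intermolecular etherification through the free C7 phenol and, if closure is slow, with alkylation of the reduced azodicarboxylate. The fallback sets out from 14 and returns at 16. It separates activation from closure.
- Mesylation while both phenols are still protected (MsCl, Et3N, CH2Cl2, 0 °C) gives (2S)-3-[2,4-bis(benzyloxy)-3-methoxyphenyl]-2-(2,3,4,5-tetramethoxyphenyl)propyl methanesulfonate F7.
- Hydrogenolysis (H2, Pd/C, EtOAc) gives (2S)-3-(2,4-dihydroxy-3-methoxyphenyl)-2-(2,3,4,5-tetramethoxyphenyl)propyl methanesulfonate F8.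
- Slow addition of F8 to K2CO3 in MeCN at 50 °C closes O1–C2 by intramolecular Williamson etherification to give 16.

**Step 1.** Over-formylation, O-formylation or poor recovery of the water-soluble dihydroxy aldehyde may lower the throughput of the ring-A branch. The fallback sets out from 1 and returns at 6, bypassing steps 1 to 3.
- Double benzylation of 1 (BnBr, K2CO3, DMF) gives 1,3-bis(benzyloxy)-2-methoxybenzene F9.
- Bromination with N-bromosuccinimide in MeCN at the position ortho and para to the two benzyloxy groups gives 1,3-bis(benzyloxy)-4-bromo-2-methoxybenzene F10.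
- Palladium-catalysed hydroxylation (Pd2(dba)3, 2-di-tert-butylphosphino-2',4',6'-triisopropylbiphenyl, KOH, dioxane/H2O, 100 °C) gives 6.

## Further compounds

F1 | step 5 | 1,3-bis(benzyloxy)-4-ethenyl-2-methoxybenzene | C=Cc1ccc(OCc2ccccc2)c(OC)c1OCc1ccccc1
F2 | step 5 | 2-[2,4-bis(benzyloxy)-3-methoxyphenyl]ethanol | OCCc1ccc(OCc2ccccc2)c(OC)c1OCc1ccccc1
F3 | step 5 | 2-[2,4-bis(benzyloxy)-3-methoxyphenyl]ethyl N,N-diisopropylcarbamate | CC(C)N(C(C)C)C(=O)OCCc1ccc(OCc2ccccc2)c(OC)c1OCc1ccccc1
F4 | step 5 | 4,4,5,5-tetramethyl-2-(2,3,4,5-tetramethoxyphenyl)-1,3,2-dioxaborolane | COc1cc(B2OC(C)(C)C(C)(C)O2)c(OC)c(OC)c1OC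
F5 | step 6 | 1-[(2R)-1-[2,4-bis(benzyloxy)-3-methoxyphenyl]but-3-en-2-yl]-2,3,4,5-tetramethoxybenzene | COc1cc([C@H](Cc2ccc(OCc3ccccc3)c(OC)c2OCc2ccccc2)C=C)c(OC)c(OC)c1OC
F6 | step 6 | (2S)-3-[2,4-bis(benzyloxy)-3-methoxyphenyl]-2-(2,3,4,5-tetramethoxyphenyl)propanal | COc1cc([C@H](Cc2ccc(OCc3ccccc3)c(OC)c2OCc2ccccc2)C=O)c(OC)c(OC)c1OC
F7 | step 8 | (2S)-3-[2,4-bis(benzyloxy)-3-methoxyphenyl]-2-(2,3,4,5-tetramethoxyphenyl)propyl methanesulfonate | COc1cc([C@H](Cc2ccc(OCc3ccccc3)c(OC)c2OCc2ccccc2)COS(C)(=O)=O)c(OC)c(OC)c1OC
F8 | step 8 | (2S)-3-(2,4-dihydroxy-3-methoxyphenyl)-2-(2,3,4,5-tetramethoxyphenyl)propyl methanesulfonate | COc1cc([C@H](Cc2ccc(O)c(OC)c2O)COS(C)(=O)=O)c(OC)c(OC)c1OC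
F9 | step 1 | 1,3-bis(benzyloxy)-2-methoxybenzene | COc1c(OCc2ccccc2)cccc1OCc1ccccc1
F10 | step 1 | 1,3-bis(benzyloxy)-4-bromo-2-methoxybenzene | COc1c(OCc2ccccc2)ccc(Br)c1OCc1ccccc1
A1 | alternative 1 | 5-[(3S)-7-benzyloxy-8-methoxychroman-3-yl]-2,3-dimethoxy-1,4-benzoquinone | COC1=C(OC)C(=O)C([C@H]2COc3c(ccc(OCc4ccccc4)c3OC)C2)=CC1=O
A2 | alternative 1 | 4-{[(3S)-7-benzyloxy-8-methoxychroman-3-yl]ethynyl}-4-hydroxy-2,3-dimethoxycyclobut-2-en-1-one | COC1=C(OC)C(O)(C#C[C@H]2COc3c(ccc(OCc4ccccc4)c3OC)C2)C1=O
A3 | alternative 1 | (3S)-7-benzyloxy-3-ethynyl-8-methoxychroman | C#C[C@H]1COc2c(ccc(OCc3ccccc3)c2OC)C1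
A4 | alternative 1 | dimethyl squarate (3,4-dimethoxycyclobut-3-ene-1,2-dione) | COC1=C(OC)C(=O)C1=O
A5 | alternative 2 | 7-benzyloxy-8-methoxy-3-(2,3,4,5-tetramethoxyphenyl)chromenylium chloride | COc1cc(-c2c[o+]c3c(OC)c(OCc4ccccc4)ccc3c2)c(OC)c(OC)c1OC.[Cl-]
A6 | alternative 2 | 6-benzyloxy-7-methoxybenzofuran | COc1c(OCc2ccccc2)ccc2ccoc12
A7 | alternative 2 | 3-chloro-3-(2,3,4,5-tetramethoxyphenyl)-3H-diazirine | COc1cc(C2(Cl)N=N2)c(OC)c(OC)c1OC
A8 | alternative 3 | (3S)-7-benzyloxy-8-methoxy-3-(2,3,4,5-tetramethoxyphenyl)chroman-2-one | COc1cc([C@H]2C(=O)Oc3c(ccc(OCc4ccccc4)c3OC)C2)c(OC)c(OC)c1OC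
A9 | alternative 3 | 3-benzyloxy-2-methoxy-6-methylidenecyclohexa-2,4-dien-1-one | C=C1C=CC(OCc2ccccc2)=C(OC)C1=O
A10 | alternative 3 | 1-(imidazol-1-yl)-2-(2,3,4,5-tetramethoxyphenyl)ethanone | COc1cc(CC(=O)n2ccnc2)c(OC)c(OC)c1OC
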